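The six-membered ring is read as the enol ether (O1–C7a=C7–C6=O) of a cyclohexane-1,3-dione whose C5 bears methoxy and allyl. Everything rests on stitching an acetyl unit (C6–C7) between C5 and the lactone carbonyl C7a of a trans-γ-aryl-β-methyl butyrolactone. In one flask the lactone enolate adds to allyl 2-methoxyacrylate, the resulting C5 ester enolate is C-acetylated (C6–C5) and the methyl ketone closes onto the lactone carbonyl by Dieckmann condensation (C7–C7a). The C5 allyl ester then becomes the C5 allyl group by catalyst-controlled decarboxylative allylation, and γ-bromination/dehydrobromination installs C3a=C4.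

Key step: step 5

Remarks on the chemistry
- Atom labels follow benzofuran numbering of the target: O1, C2 (aryl), C3 (methyl), C3a, C4, C5 (OMe, allyl), C6 (C=O), C7, C7a.
- Assumption: methyl 2-methoxyacrylate (9) is purchased.
- Assumption: the senses of induction of (R)-TRIP (step 1) and (S)-t-Bu-PHOX (step 7) are taken by analogy with simple aryl aldehydes and 2-alkylcyclohexanone enolates; the antipodal catalyst is the remedy if either is reversed.

Step 1
Reactants: 1 3,4-dimethoxybenzaldehyde; 2 (E)-crotylboronic acid pinacol ester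
Product: 4 (1R,2R)-1-(3,4-dimethoxyphenyl)-2-methylbut-3-en-1-ol, via pinacol borate ester 3 (not isolated)
Conditions: (R)-TRIP (5 mol %), 4 Å MS, PhMe, −30 °C; aq. NaHCO3
Reagents that add atoms: none
Why: Chiral phosphoric acid-catalysed crotylboration through a closed chair transition state; the (E)-boronate should give the anti adduct and the catalyst fixes the aldehyde face, so C2 and C3 are set here (expected 1R,2R).

Step 2
Reactants: 4 (1R,2R)-1-(3,4-dimethoxyphenyl)-2-methylbut-3-en-1-ol
Product: 6 (1R,2R)-1-(3,4-dimethoxyphenyl)-2-methylbutane-1,4-diol, via bis(9-BBN) adduct 5 (not isolated)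
Conditions: 9-BBN (2.3 eq), THF, 0 °C to rt; then 3 M NaOH, 30% H2O2, 0 °C
Reagents that add atoms: hydrogen peroxide, OO
Why: Anti-Markovnikov hydroboration of the terminal alkene and oxidative work-up (hydroboration–oxidation) should give the primary alcohol without touching either stereocentre.

Step 3
Reactants: 6 (1R,2R)-1-(3,4-dimethoxyphenyl)-2-methylbutane-1,4-diol
Product: 8 (4R,5R)-5-(3,4-dimethoxyphenyl)-4-methyldihydrofuran-2(3H)-one, via lactol 7 (not isolated)
Conditions: TEMPO (0.2 eq), PhI(OAc)2 (2.5 eq), CH2Cl2, rt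
Reagents that add atoms: none
Why: TEMPO/PhI(OAc)2 oxidises the primary alcohol first; the aldehyde is trapped by the benzylic hydroxyl as lactol 7 and oxidised on to the trans γ-lactone (oxidative lactonisation).

Step 4
Reactants: 9 methyl 2-methoxyacrylate; 10 allyl alcohol
Product: 11 allyl 2-methoxyacrylate
Conditions: Ti(OiPr)4 (5 mol %), BHT (cat.), excess 10, 90 °C, MeOH distilled off
Reagents that add atoms: none
Why: Titanate-catalysed transesterification driven by removal of methanol; the donor-substituted acrylate is a poor oxa-Michael acceptor, so the alkene should survive.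

Step 5
Reactants: 8 (4R,5R)-5-(3,4-dimethoxyphenyl)-4-methyldihydrofuran-2(3H)-one; 11 allyl 2-methoxyacrylate; 12 acetyl chloride
Product: 16 allyl (5R)-5-[(1R,2R)-1-(3,4-dimethoxyphenyl)-1-hydroxypropan-2-yl]-1-methoxy-2,4-dioxocyclohexane-1-carboxylate (C1 epimers), via lactone lithium enolate 13 (not isolated), via Michael adduct enolate 14 (not isolated), via beta-keto ester 15 (not isolated)
Conditions: LiHMDS (1.05 eq), THF, −78 °C; 11 (1.0 eq), −78 to −45 °C; cannulate into 12 (1.3 eq), THF, −78 °C; LiHMDS (3.5 eq), −78 to 0 °C; 1 M HCl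
Reagents that add atoms: none
Why: Enolate 13 adds to acrylate 11 anti to the C3 methyl, which forms C3a–C4 and delivers the α-methoxy ester enolate 14 regiospecifically at C5; C-acylation of 14 by 12 makes the C6–C5 bond (15), and the methyl ketone enolate raised by the second portion of LiHMDS attacks the lactone carbonyl C7a, expels the C2 alkoxide and seals the C7–C7a bond as the doubly stabilised 1,3-diketone enolate. The closest known reaction types are the tandem Michael addition/enolate acylation and the Dieckmann (intramolecular Claisen) route to cyclohexane-1,3-diones. The ring closes in the 6-(enolendo)-exo-trig mode. C3a is set trans to the C3 methyl by substrate control and C5 forms as a mixture; neither matters later, because C5 is re-formed through a planar palladium enolate in step 7 and C3a becomes sp2 in step 8. The step needs C-acylation at C5 and not at C3a, which is secured by generating the C5 enolate through the conjugate addition and trapping it cold by inverse addition before proton exchange; it also needs the C7 enolate to choose the lactone carbonyl, the only carbonyl within reach of a six-membered ring.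

Step 6
Reactants: 16 allyl (5R)-5-[(1R,2R)-1-(3,4-dimethoxyphenyl)-1-hydroxypropan-2-yl]-1-methoxy-2,4-dioxocyclohexane-1-carboxylate
Product: 17 allyl (2R,3R,3aR)-2-(3,4-dimethoxyphenyl)-5-methoxy-3-methyl-6-oxo-2,3,3a,4,5,6-hexahydrobenzofuran-5-carboxylate (C5 epimers)
Conditions: CSA (10 mol %), 4 Å MS, CH2Cl2, rt to 40 °C
Reagents that add atoms: none
Why: Acid-catalysed intramolecular enol etherification of the cyclic 1,3-dione (vinylogous esterification) re-forms O1–C7a; only the C7a carbonyl allows a five-membered ring, and the trans C2/C3 arrangement is also the thermodynamic one should C2 ionise.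

Step 7
Reactants: 17 allyl (2R,3R,3aR)-2-(3,4-dimethoxyphenyl)-5-methoxy-3-methyl-6-oxo-2,3,3a,4,5,6-hexahydrobenzofuran-5-carboxylate
Product: 18 (2R,3R,3aR,5S)-5-allyl-2-(3,4-dimethoxyphenyl)-5-methoxy-3-methyl-2,3,3a,4-tetrahydrobenzofuran-6(5H)-one
Conditions: Pd2(dba)3 (2.5 mol %), (S)-t-Bu-PHOX (6.5 mol %), PhMe, 30 °C
Reagents that add atoms: none
Why: Stereoablative palladium-catalysed decarboxylative asymmetric allylic alkylation (Tsuji–Trost type) of an α-alkoxy β-keto allyl ester: both C5 epimers of 17 collapse to one palladium enolate and the PHOX ligand controls the face of C5–allyl bond formation, so C5 (S) is set under catalyst control.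

Step 8
Reactants: 18 (2R,3R,3aR,5S)-5-allyl-2-(3,4-dimethoxyphenyl)-5-methoxy-3-methyl-2,3,3a,4-tetrahydrobenzofuran-6(5H)-one
Product: 20 (2R,3R,5S)-5-allyl-2-(3,4-dimethoxyphenyl)-5-methoxy-3-methyl-6-(trimethylsilyloxy)-2,3,4,5-tetrahydrobenzofuran, via lithium dienolate 19 (not isolated)
Conditions: LDA (1.3 eq), THF, −78 °C; TMSCl (2 eq), −78 to 0 °C; pentane, cold aq. NaHCO3; used crude
Reagents that add atoms: chlorotrimethylsilane, C[Si](C)(C)Cl
Why: With C5 quaternary the only acidic hydrogen is the γ-H at C3a, so kinetic γ-deprotonation of the vinylogous ester and O-silylation should give the 2-silyloxy diene (extended enolate formation); the transient C3a centre is erased.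

Step 9
Reactants: 20 (2R,3R,5S)-5-allyl-2-(3,4-dimethoxyphenyl)-5-methoxy-3-methyl-6-(trimethylsilyloxy)-2,3,4,5-tetrahydrobenzofuran
Product: 22 (2R,3R,5S)-5-allyl-2-(3,4-dimethoxyphenyl)-5-methoxy-3-methyl-2,3-dihydrobenzofuran-6(5H)-one, via tertiary bromide 21 (not isolated)
Conditions: NBS (1.05 eq), THF, −78 °C; then DBU (2.5 eq), −78 °C to rt
Reagents that add atoms: none
Why: NBS should brominate the diene terminus C3a (β to O1, vinylogous to OSiMe3) anti to the C3 methyl to give 21; anti E2 with DBU can then only use a C4 hydrogen, because C3–H is syn to bromine, which gives the C3a=C4 dienone (γ-bromination/dehydrobromination of a dienol ether).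

Compound list
1 | 3,4-dimethoxybenzaldehyde | COc1ccc(C=O)cc1OC | starting material
2 | (E)-crotylboronic acid pinacol ester | C/C=C/CB1OC(C)(C)C(C)(C)O1 | starting material
3 | pinacol borate ester of alcohol 4 | CC1(C)OB(O[C@@H](c2ccc(OC)c(OC)c2)[C@@H](C=C)C)OC1(C)C | intermediate
4 | (1R,2R)-1-(3,4-dimethoxyphenyl)-2-methylbut-3-en-1-ol | O[C@@H](c1ccc(OC)c(OC)c1)[C@@H](C=C)C | intermediate
5 | O,C-bis(9-borabicyclo[3.3.1]nonan-9-yl) adduct of 4 | O(B1C2CCCC1CCC2)[C@@H](c1ccc(OC)c(OC)c1)[C@@H](CCB1C2CCCC1CCC2)C | intermediate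
6 | (1R,2R)-1-(3,4-dimethoxyphenyl)-2-methylbutane-1,4-diol | O[C@@H](c1ccc(OC)c(OC)c1)[C@@H](CCO)C | intermediate
7 | (4R,5R)-5-(3,4-dimethoxyphenyl)-4-methyltetrahydrofuran-2-ol (anomers) | O1[C@@H](c2ccc(OC)c(OC)c2)[C@@H](CC1O)C | intermediate
8 | (4R,5R)-5-(3,4-dimethoxyphenyl)-4-methyldihydrofuran-2(3H)-one | O1[C@@H](c2ccc(OC)c(OC)c2)[C@@H](CC1=O)C | intermediate
9 | methyl 2-methoxyacrylate | C=C(OC)C(=O)OC | starting material
10 | allyl alcohol | C=CCO | starting material
11 | allyl 2-methoxyacrylate | C=C(OC)C(=O)OCC=C | intermediate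
12 | acetyl chloride | CC(Cl)=O | starting material
13 | lithium enolate of lactone 8 | O1[C@@H](c2ccc(OC)c(OC)c2)[C@@H](C=C1[O-])C.[Li+] | intermediate
14 | lithium enolate of allyl 2-methoxy-3-[(3R,4R,5R)-5-(3,4-dimethoxyphenyl)-4-methyl-2-oxotetrahydrofuran-3-yl]propanoate | O1[C@@H](c2ccc(OC)c(OC)c2)[C@H](C)[C@@H](CC(OC)=C([O-])OCC=C)C1=O.[Li+] | intermediate
15 | allyl 2-acetyl-2-methoxy-3-[(3R,4R,5R)-5-(3,4-dimethoxyphenyl)-4-methyl-2-oxotetrahydrofuran-3-yl]propanoate (C2 epimers) | O1[C@@H](c2ccc(OC)c(OC)c2)[C@H](C)[C@@H](CC(OC)(C(C)=O)C(=O)OCC=C)C1=O | intermediate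
16 | allyl (5R)-5-[(1R,2R)-1-(3,4-dimethoxyphenyl)-1-hydroxypropan-2-yl]-1-methoxy-2,4-dioxocyclohexane-1-carboxylate (C1 epimers) | O[C@@H](c1ccc(OC)c(OC)c1)[C@H](C)[C@H]1CC(OC)(C(=O)OCC=C)C(=O)CC1=O | intermediate
17 | allyl (2R,3R,3aR)-2-(3,4-dimethoxyphenyl)-5-methoxy-3-methyl-6-oxo-2,3,3a,4,5,6-hexahydrobenzofuran-5-carboxylate (C5 epimers) | O1[C@@H](c2ccc(OC)c(OC)c2)[C@H](C)[C@H]3CC(OC)(C(=O)OCC=C)C(=O)C=C13 | intermediate
18 | (2R,3R,3aR,5S)-5-allyl-2-(3,4-dimethoxyphenyl)-5-methoxy-3-methyl-2,3,3a,4-tetrahydrobenzofuran-6(5H)-one | C=CC[C@]1(OC)C[C@H]2C(=CC1=O)O[C@@H](c1ccc(OC)c(OC)c1)[C@@H]2C | intermediate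
19 | lithium dienolate of 18 | C=CC[C@]1(OC)CC2=C(C=C1[O-])O[C@@H](c1ccc(OC)c(OC)c1)[C@@H]2C.[Li+] | intermediate
20 | (2R,3R,5S)-5-allyl-2-(3,4-dimethoxyphenyl)-5-methoxy-3-methyl-6-(trimethylsilyloxy)-2,3,4,5-tetrahydrobenzofuran | C=CC[C@]1(OC)CC2=C(C=C1O[Si](C)(C)C)O[C@@H](c1ccc(OC)c(OC)c1)[C@@H]2C | intermediate
21 | (2R,3S,3aR,5S)-5-allyl-3a-bromo-2-(3,4-dimethoxyphenyl)-5-methoxy-3-methyl-2,3,3a,4-tetrahydrobenzofuran-6(5H)-one | C=CC[C@]1(OC)C[C@]2(Br)C(=CC1=O)O[C@@H](c1ccc(OC)c(OC)c1)[C@@H]2C | intermediate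
22 | (2R,3R,5S)-5-allyl-2-(3,4-dimethoxyphenyl)-5-methoxy-3-methyl-2,3-dihydrobenzofuran-6(5H)-one | C=CC[C@]1(OC)C=C2C(=CC1=O)O[C@@H](c1ccc(OC)c(OC)c1)[C@@H]2C | target

Total step count: 9
Longest linear sequence: 8 steps (1, 2, 3, 5, 6, 7, 8, 9)

Steps most likely to fail

1. Step 5. The conjugate addition to the donor-substituted acrylate may be slow, the C5 enolate may exchange a proton with C3a before it is acylated, and O-acylation may compete with C-acylation. Fallback, setting out from 8: α-methylenation (LiHMDS, Eschenmoser's salt; then MeI, NaHCO3) passes through the Mannich base F1 to the α-methylene lactone F2. Separately, commercial allyl acetoacetate is converted by diazo transfer (p-ABSA, Et3N) into allyl 2-diazo-3-oxobutanoate F3 and then, by Rh2(OAc)4-catalysed O–H insertion into methanol, into allyl 2-methoxy-3-oxobutanoate F4. DBU-catalysed Michael addition of F4 to F2 should give 15 as an isolated compound, and LiHMDS closes it to 16, where the route is rejoined. In this variant the acetyl unit arrives already attached to C5 and the ring is made by a Michael/Dieckmann annulation.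

2. Step 7. Catalyst control may be eroded by the α-methoxy group or opposed by the resident stereocentres (poor facial selectivity), and the palladium enolate may be protonated instead of allylated.

3. Step 9. Bromine may enter at C7 or on the face syn to the C3 methyl, after which elimination toward C3 competes with elimination toward C4 (loss of regiocontrol). Fallback, setting out from 20: Saegusa–Ito oxidation (Pd(OAc)2, MeCN, rt), in which β-hydride elimination from the palladium dienolate replaces the bromide E2, should lead directly to 22; no new compound is involved.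

Further compounds
F1 | step 5 | (3S,4R,5R)-5-(3,4-dimethoxyphenyl)-3-[(dimethylamino)methyl]-4-methyldihydrofuran-2(3H)-one | O1[C@@H](c2ccc(OC)c(OC)c2)[C@H](C)[C@@H](CN(C)C)C1=O
F2 | step 5 | (4R,5R)-5-(3,4-dimethoxyphenyl)-4-methyl-3-methylidenedihydrofuran-2(3H)-one | O1[C@@H](c2ccc(OC)c(OC)c2)[C@H](C)C(=C)C1=O
F3 | step 5 | allyl 2-diazo-3-oxobutanoate | CC(=O)C(=[N+]=[N-])C(=O)OCC=C
F4 | step 5 | allyl 2-methoxy-3-oxobutanoate | CC(=O)C(OC)C(=O)OCC=C
F0 | step 9 | none | none
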